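## Structural features

Septeremophilane G is a trinor-eremophilane: a bicyclo[4.4.0]decane in which the saturated ring A (C1–C5 and C10) shares the C5–C10 bond with ring B (C5–C10), a cross-conjugated 2-hydroxycyclohexa-2,5-dienone (C6=C7–OH, C8=O, C9=C10). Ring A carries four contiguous stereocentres: C2 (R, free hydroxyl), C3 (R, acyloxy), C4 (R, secondary methyl) and the quaternary C5 (S, angular methyl). The C3 oxygen and both methyl groups lie on one face and the C2 hydroxyl on the other, so the diol is trans and the methyls are cis. The C3 oxygen is esterified by (2E,4E,6S)-6-methylocta-2,4-dienoic acid, whose remote stereocentre is α to a carbonyl at the aldehyde stage of its preparation. Fragile elements are the diosphenol (an acidic enol, easily silylated, acylated and oxidised), the dienone, the dienoate (E/Z isomerisation, conjugate addition) and the mono-acylated trans-diol, in which the ester can migrate from O3 to O2. The real difficulty is the vicinal pair C4/C5, a tertiary centre next to an all-carbon quaternary centre, cis-dimethylated and correctly related to the C2/C3 diol; the second difficulty is telling two neighbouring secondary hydroxyls apart. The key step exploits the fact that C1, C2 and C3 with their trans-dioxygenation are C6, C5 and C4 of (−)-quinic acid: once the carboxyl carbon is removed, ring A exists as a cyclohexenone (C10=O, C5=C4) whose β-carbon C4 and α-carbon C5 accept the methyl group and the first three carbons of ring B, while a disiloxane bridge across O2 and O3 freezes the ring and directs both additions.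

## Logic of the disconnections

**Ester C3–O bond.** 27 is opened at the acyl C–O bond to 24 and a ring alcohol masked on O2 and on the enol oxygen O7 (26 from 19 and 24 via 25). Cutting here keeps the isomerisable dienoate out of every oxidation, organometallic and metathesis step and makes the plan convergent. The forward steps must acylate a hindered secondary hydroxyl without isomerising the diene and then remove two silyl groups without moving the ester to O2.

**O2/O3 differentiation.** 19 goes back to 18 and this to 17 by exchanging the O2/O3 bridge for silyl groups on O2 and O7 only. No skeletal bond is cut; the gain is that one protecting group serves ring A from 3 to 17. The demand is a site-selective silylation that leaves the more hindered O3–H free.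

**Oxidation pattern of ring B.** 17 is simplified to 15 (via 16) by removing two oxidation levels at C7/C8 and adding water back across C9=C10, and 15 to 14 by removing both hydroxyls. The whole diosphenol-dienone thus derives from one isolated olefin and one tertiary alcohol. Forward, the dihydroxylation may take either face, but the oxidation must expel the C10 hydroxyl once C8 is a ketone.

**C7=C8 and C9–C10.** 14 is cut at the C7=C8 double bond to 13, and 13 at C9–C10 to 12 and an allyl nucleophile. The bicycle is reduced to a monocyclic ketone with one allyl group. Forward, the nucleophile must add to a neopentyl ketone without enolising it and from the face that leaves both allyl groups cis, so that the locked chair can close.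

**Key disconnection, C4–CH3 and C5–C6.** 12 is cut at both bonds in one operation to 9, a methyl nucleophile and 10 (via 11). Both new stereocentres, including the quaternary one, go back to a flat sp2 pair, and the precursor is a simple chiral-pool enone. Forward, the methyl must enter axially at C4 and the allyl group at C5 anti to it; both depend on the rigid bridge, and the enolate must react on carbon before it equilibrates.

**C5–CH3.** 9 is cut at the vinylic methyl bond to 8, and 8 to 7. This is a two-step α-functionalisation that leads back to the unsubstituted enone. The coupling must be mild because O2 is β to the ketone.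

**Ring A from the chiral pool.** 7 goes back to 5 (via 6) by adding water across the olefin, 5 to 4 by re-attaching the excised carbon as CH2OH, 4 to 3 by oxidation level, 3 to 2 by removing the bridge, and 2 to 1. No stereocentre is made: C2 and C3 of 27 are C5 and C4 of 1. The demands are regioselective bridging of the trans-diequatorial 4,5-diol and an elimination that stops at the enone and does not run on to a phenol.

**Side chain.** 24 is taken back through 23 to 21 and 22 by cutting the C4′=C5′ double bond, and 21 to 20. The stereocentre is bought. The forward steps must not racemise 21 and must deliver the 2E,4E geometry.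

## Other disconnections considered

Alternative 1: The cut runs through C7–C8 and, transiently, C5–C10, so that ring B is traced back to the trans-1,2-divinylcyclohexanol A1 (C4 methyl, C3 ketal, methyl and vinyl on C5, hydroxyl and vinyl on C10).
- Forward step: heating A1 to about 200 °C with DBU would bring about an oxy-Cope shift that forms C7–C8 and breaks C5–C10, expanding ring A to the cyclodec-5-enone A2 (C10 ketone, C5=C6 olefin). A transannular carbonyl-ene reaction would then re-form C5–C10, shift the olefin to C6=C7 and give decalinol A3.
- In its favour: one reagent-free, atom-economic operation closes ring B and creates the quaternary C5. It ends with the same C10 carbinol that the chosen plan reaches in step 9 and uses for the C9=C10 olefin; on this point it is the equal. In ring formation per operation it is the better, since step 8 closes no ring.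
- Against it here: A3 has no oxygen at C2 and a ketone level at C3, so the trans-diol would have to be completed late (α-hydroxylation, diastereoselective reduction) and its hydroxyls still differentiated. The cis relationship of the C4 and C5 methyls would rest on the conformation of a ten-membered transition state. The absolute configuration would need a separate asymmetric step on the way to A1, and 200 °C limits what can be carried.
- Comparison: structurally the cascade reaches the bare skeleton faster. Mechanistically it is a concerted pericyclic sequence whose diastereocontrol is less predictable than axial attack on a locked half-chair. In step economy its short skeleton synthesis is expected to be offset by the redox and hydroxylation work in ring A, which the chosen plan avoids by taking C2 and C3 from the chiral pool.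

Alternative 2: The cut removes C5–C10 and C6–C7 together and leads back to the acyclic triene A4, in which a 1,2-dioxygenated diene (C7=C8–C9=C10) is tethered through C1–C4 to a β-methyl vinyl sulfone (C5=C6).
- Forward step: heating A4 would give, by intramolecular Diels–Alder reaction, the bicyclic sulfone A5 with rings A and B closed at once.
- In its favour: two rings, two C–C bonds and the quaternary centre arise in one step. Ring B arrives oxygenated at C7 and C8, with a sulfone that can leave as sulfinate to unveil C6=C7 and a silyl enol ether that allows dehydrogenation to C9=C10. O2 and O3 carry different protecting groups from the start, which is better than the chosen plan, where they are differentiated only in steps 13 and 14.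
- Against it here: A4 has three contiguous stereocentres (C2, C3, C4) that must each be made by asymmetric synthesis, plus a sensitive, geometry-defined dioxygenated diene. The dienophile is trisubstituted and must form a quaternary centre, so forcing conditions are likely. The facial selectivity at C5 relative to C4 would rest on allylic strain in a flexible tether.
- Comparison: structurally it is more convergent and builds more per step. Mechanistically the cycloaddition is concerted and its regiochemistry is fixed by the tether, but its stereocontrol is less secure than a conformationally locked ring. In step economy the gain of the key step is expected to be consumed by the length of the route to A4.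

Alternative 3: The cut is C1–C10 and leads back to the 4,4-disubstituted cyclohexa-2,5-dienone A6, whose side chain on C5 carries C4 (methyl), C3 (PMB ether) and a methyl ketone (C2, C1).
- Forward step: a chiral primary amine would convert the methyl ketone of A6 into its less substituted enamine, whose carbon C1 adds to C10 of one enone arm and gives the cis-fused bicyclic diketone A7.
- In its favour: a catalytic step closes ring A and fixes the quaternary C5 by selecting one of two enone arms, with cis fusion dictated by geometry. The C8 carbonyl and the C6=C7 olefin of the target are already in place. In catalytic setting of the quaternary centre and in ring formation it is the better of the two plans.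
- Against it here: C3 and C4 are already stereogenic in A6, so the arms are diastereotopic and the catalyst must match or override the substrate. Preparing A6 with a defined C4 next to the quaternary dienone carbon moves the central problem and does not remove it. C3 sits α to the C2 ketone and can epimerise under enamine conditions. C2 must later be reduced to the alcohol trans to O3, C9=C10 must be re-introduced by dehydrogenation, and C7 must be hydroxylated.
- Comparison: structurally it forms a ring where step 8 forms none. Mechanistically it relies on catalyst control in a double-diastereoselection setting, whereas the chosen plan relies on substrate control from a rigid ring. In step economy the later oxidation-state corrections in both rings are expected to make it no shorter.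

Key step: step 8

Remarks on the chemistry:
- Locants C1–C10 are those of the target decalin; monocyclic compounds are also named with cyclohexane locants. TIPDS = 1,1,3,3-tetraisopropyldisiloxane-1,3-diyl; TBS = tert-butyldimethylsilyl.
- Configuration check: traced atom by atom, C2 (R), C3 (R), C4 (R) and C5 (S) of 27 agree with the configurations drawn for 9 and 12 and with C5 and C4 of 1; no structure needed correction.
- Assumption: OsO4 may attack either face of ring B in step 11; both cis-diols converge in step 12, so C7 and C8 of 15 carry no descriptor.
- Assumption: the enol (diosphenol) tautomers written for 17, 18 and 27 are taken to be the stable forms.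

## Route

Step 1
Reactants: 1 (−)-quinic acid
Product: 2 methyl quinate
Conditions: MeOH, camphor-10-sulfonic acid (cat.), reflux
Reagents that add atoms: methanol, CO
Why: Fischer esterification; any lactone formed under acid is reopened by methanol, and no stereocentre is touched.

Step 2
Reactants: 2 methyl quinate
Product: 3 methyl 4,5-O-TIPDS-quinate (1-OH and 3-OH free)
Conditions: TIPDSCl2, imidazole, DMF, 0 °C → rt
Reagents that add atoms: 1,3-dichloro-1,1,3,3-tetraisopropyldisiloxane, CC(C)[Si](Cl)(C(C)C)O[Si](Cl)(C(C)C)C(C)C
Why: Silylation of the least hindered equatorial 5-OH followed by ring closure onto the neighbouring equatorial 4-OH gives the strain-free trans-fused seven-membered disiloxane; the axial 3-OH and the tertiary 1-OH are poorer partners. Bifunctional silyl protection of a trans-diequatorial diol.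

Step 3
Reactants: 3 methyl 4,5-O-TIPDS-quinate
Product: 4 4,5-O-TIPDS-1-(hydroxymethyl)cyclohexane-1,3,4,5-tetrol (quinic acid configuration)
Conditions: NaBH4, EtOH, 0 °C → rt
Reagents that add atoms: none
Why: Borohydride reduction of an α-hydroxy ester, activated by the neighbouring tertiary hydroxyl, gives the 1,2-diol; silyl ethers are inert.

Step 4
Reactants: 4 4,5-O-TIPDS-1-(hydroxymethyl)cyclohexane-1,3,4,5-tetrol
Product: 5 3-hydroxy-4,5-O-TIPDS-4,5-dihydroxycyclohexan-1-one (3-OH axial; cis to O4)
Conditions: NaIO4, THF–H2O (pH 7 buffer), 0 °C → rt
Reagents that add atoms: none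
Why: Periodate glycol cleavage of the only free 1,2-diol (tertiary C1–OH/CH2OH) excises the former carboxyl carbon as formaldehyde and leaves the ketone; the 3-OH has no free vicinal partner.

Step 5
Reactants: 5 3-hydroxy-4,5-O-TIPDS-4,5-dihydroxycyclohexan-1-one
Product: 7 (4R,5R)-4,5-O-TIPDS-4,5-dihydroxycyclohex-2-en-1-one, via 3-O-mesylate 6 (not isolated)
Conditions: MsCl, Et3N, CH2Cl2, 0 °C → rt
Reagents that add atoms: none
Why: Mesylation of the axial β-hydroxyl and E1cB elimination through the ketone enolate give the conjugated enone. The bridge-locked equatorial O5 lies near the nodal plane of the enolate and is not expelled, so aromatisation is avoided.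

Step 6
Reactants: 7 (4R,5R)-4,5-O-TIPDS-4,5-dihydroxycyclohex-2-en-1-one
Product: 8 (4R,5R)-2-iodo-4,5-O-TIPDS-4,5-dihydroxycyclohex-2-en-1-one
Conditions: I2, pyridine, CH2Cl2, 0 °C → rt
Reagents that add atoms: iodine, II
Why: α-Iodination of an enone by conjugate addition of pyridine, iodination of the resulting enolate and E1cB loss of pyridine (Baylis–Hillman-type sequence); C2 is the only α-vinylic position.

Step 7
Reactants: 8 (4R,5R)-2-iodo-4,5-O-TIPDS-4,5-dihydroxycyclohex-2-en-1-one
Product: 9 (4R,5R)-2-methyl-4,5-O-TIPDS-4,5-dihydroxycyclohex-2-en-1-one
Conditions: MeZnCl, Pd(PPh3)4 (5 mol %), THF, 0 °C → rt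
Reagents that add atoms: methylzinc chloride, C[Zn]Cl
Why: Negishi coupling: oxidative addition of zerovalent palladium into the vinylic C–I bond, transmetalation from zinc and reductive elimination. The neutral, room-temperature conditions spare the β-siloxy ketone.

Step 8
Reactants: 9 (4R,5R)-2-methyl-4,5-O-TIPDS-4,5-dihydroxycyclohex-2-en-1-one; 10 allyl bromide
Product: 12 (2R,3R,4R,5R)-2-allyl-2,3-dimethyl-4,5-O-TIPDS-4,5-dihydroxycyclohexan-1-one (allyl ketone), via lithium enolate 11 (not isolated)
Conditions: CuI, MeLi (2 equiv), Et2O, 0 °C; add 9, −78 → −30 °C; then 10, THF–DMPU, −30 °C → rt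
Reagents that add atoms: methyllithium, [Li]C (delivered as lithium dimethylcuprate, [Li+].C[Cu-]C)
Why: Me2CuLi forms a π-complex with the enone and transfers methyl to the β-carbon C4 through a trivalent copper intermediate and reductive elimination (1,4-addition of a Gilman cuprate), giving the regiodefined lithium enolate 11 (C10–OLi, C5=C10). No ring is closed in this step. C4 is controlled by the disiloxane bridge, which holds O2 and O3 diequatorial and so fixes one half-chair: the stereoelectronically required axial (antiparallel) approach to C4 comes from the face anti to the pseudoaxial C3–H, so the methyl should end up axial and cis to the C3 oxygen. The enolate is then C-allylated at C5 by 10 in an SN2 reaction once DMPU has loosened the aggregates; the closest known reaction type is the tandem conjugate addition–enolate alkylation (vicinal dialkylation) of cyclohexenones. C5 is controlled by the new C4 methyl, because axial attack through a chair-like transition state and approach anti to the axial C4 methyl are the same face; the allyl group should therefore enter trans-diaxial to that methyl and leave the C5 methyl cis to it. The step needs regioselectivity (only the C5 enolate, secured by generating it from the enone and alkylating before it equilibrates), C- over O-allylation (soft allylic bromide, lithium counter-ion) and two facial selectivities (both secured by the locked chair). The C2 siloxy group, β to the ketone of 12, is equatorial and poorly aligned with a C1 enolate, which should retard E1cB loss under the basic conditions.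

Step 9
Reactants: 12 (2R,3R,4R,5R)-2-allyl-2,3-dimethyl-4,5-O-TIPDS-4,5-dihydroxycyclohexan-1-one
Product: 13 diallyl carbinol: 10-allyl-10-hydroxy derivative of 12 (C10–OH axial and cis to the C4 methyl; both allyl groups cis)
Conditions: CH2=CHCH2MgBr, Et2O, −78 → 0 °C
Reagents that add atoms: allylmagnesium bromide, C=CC[Mg]Br
Why: 1,2-Addition of an allyl Grignard reagent, which adds to hindered, enolisable ketones through a six-membered SE2′ transition state faster than it deprotonates them. The axial C4 methyl blocks the axial trajectory at C10, so the allyl group should enter equatorially, giving the axial alcohol with the two allyl groups cis (gauche), the arrangement needed for ring closure; the C10 centre is removed again in step 12.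

Step 10
Reactants: 13 diallyl carbinol
Product: 14 cis-fused bicyclic alcohol: 2,3-O-TIPDS-4,5-dimethyl-bicyclo[4.4.0]dec-7-ene-2,3,10-triol (C7=C8; 10-OH cis to 5-CH3)
Conditions: second-generation Grubbs catalyst (H2IMes)(PCy3)Cl2Ru=CHPh (5 mol %), CH2Cl2, 40 °C
Reagents that add atoms: none
Why: Ring-closing metathesis of the 1,7-diene releases ethene and closes the cyclohexene ring B; the axial/equatorial cis allyl groups on the locked chair are within reach, and the ruthenium carbene tolerates the free tertiary hydroxyl and the disiloxane.

Step 11
Reactants: 14 cis-fused bicyclic alcohol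
Product: 15 7,8,10-triol: cis-7,8-diol of 14 (C7/C8 configuration not defined)
Conditions: OsO4 (2 mol %), N-methylmorpholine N-oxide, acetone–H2O, rt
Reagents that add atoms: osmium tetroxide, O=[Os](=O)(=O)=O (catalytic carrier of both oxygens); N-methylmorpholine N-oxide, C[N+]1([O-])CCOCC1; water, O
Why: Catalytic syn-dihydroxylation (Upjohn conditions) of the only olefin; the facial outcome is irrelevant because C7 and C8 become sp2 in step 12.

Step 12
Reactants: 15 7,8,10-triol
Product: 17 TIPDS-bridged dienone diosphenol (2R,3R,4R,5S): 7-hydroxy-8-oxo-6,9-diene, via hydroxy diketone 16 (not isolated)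
Conditions: (COCl)2, DMSO, CH2Cl2, −78 °C; Et3N, −78 °C → rt
Reagents that add atoms: none
Why: Double Swern oxidation of the secondary diol gives the 1,2-diketone 16 without C–C cleavage. The tertiary C10 hydroxyl, now β to the C8 ketone and activated as its alkoxysulfonium ion, should be expelled by Et3N in an E1cB elimination (net loss of water) to form C9=C10. The C7 ketone then enolises toward C6 to the cross-conjugated diosphenol, which cannot aromatise because C5 is quaternary.

Step 13
Reactants: 17 TIPDS-bridged dienone diosphenol
Product: 18 (4aS,5R,6R,7R)-3,6,7-trihydroxy-4a,5-dimethyl-5,6,7,8-tetrahydronaphthalen-2(4aH)-one (desacyl septeremophilane G)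
Conditions: Bu4NF, AcOH, THF, 0 °C → rt
Reagents that add atoms: none
Why: Fluoride-mediated cleavage of both Si–O bonds of the disiloxane (driven by Si–F bond formation); acetic acid buffering keeps the acidic diosphenol and the dienone away from naked alkoxide.

Step 14
Reactants: 18 desacyl septeremophilane G
Product: 19 2,7-bis-O-TBS ether of 18 (3-OH free)
Conditions: TBSCl (2.2 equiv), imidazole, DMF, 0 °C → rt
Reagents that add atoms: tert-butyldimethylsilyl chloride, CC(C)(C)[Si](C)(C)Cl
Why: Sterically controlled silylation: the acidic enol reacts first, then the equatorial C2 hydroxyl flanked only by the C1 methylene. The C3 hydroxyl, gauche to the axial C4 methyl and next to the new C2 silyl ether, should remain free.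

Step 15
Reactants: 20 (S)-2-methylbutan-1-ol
Product: 21 (S)-2-methylbutanal
Conditions: TEMPO (10 mol %), PhI(OAc)2, CH2Cl2, rt; used at once as a dried solution
Reagents that add atoms: none
Why: Oxoammonium-mediated oxidation of a primary alcohol stops at the aldehyde; no strong base or acid is present, so the α-stereocentre should be preserved.

Step 16
Reactants: 21 (S)-2-methylbutanal; 22 triethyl 4-phosphonocrotonate
Product: 23 ethyl (2E,4E,6S)-6-methylocta-2,4-dienoate
Conditions: LiN(SiMe3)2, THF, −78 °C; then 21, −78 → 0 °C
Reagents that add atoms: none
Why: Vinylogous Horner–Wadsworth–Emmons olefination: the preformed phosphonate anion attacks the aldehyde through its α-carbon and eliminates phosphate to give the E olefin, the 2E geometry coming from the reagent. Addition of the aldehyde to the cold, fully formed anion limits epimerisation.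

Step 17
Reactants: 23 ethyl (2E,4E,6S)-6-methylocta-2,4-dienoate
Product: 24 (2E,4E,6S)-6-methylocta-2,4-dienoic acid
Conditions: LiOH, THF–MeOH–H2O, rt; then HCl to pH 3
Reagents that add atoms: lithium hydroxide, [Li+].[OH-]
Why: Saponification (acyl–oxygen cleavage by hydroxide); the stereocentre is γ,δ-remote from the carboxylate and not acidic.

Step 18
Reactants: 19 2,7-bis-O-TBS ether of 18; 24 (2E,4E,6S)-6-methylocta-2,4-dienoic acid
Product: 26 2,7-bis-O-TBS septeremophilane G, via mixed anhydride 25 (not isolated)
Conditions: 24, 2,4,6-trichlorobenzoyl chloride, Et3N, toluene, rt; then 19, DMAP, rt → 40 °C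
Reagents that add atoms: none
Why: Yamaguchi esterification: the hindered aroyl mixed anhydride is attacked by DMAP only at the dienoyl carbonyl, and the resulting acylpyridinium ion acylates the hindered C3 hydroxyl. The enol and the C2 hydroxyl are silylated and cannot compete.

Step 19
Reactants: 26 2,7-bis-O-TBS septeremophilane G
Product: 27 septeremophilane G
Conditions: HF·pyridine, pyridine, THF, 0 °C → rt
Reagents that add atoms: none
Why: Fluoride-mediated desilylation of the silyl enol ether and of the secondary silyl ether; the buffered, weakly acidic medium should suppress O3 → O2 acyl migration and leave the dienoate and the dienone untouched.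

## Compound list

1 | (−)-quinic acid, (1S,3R,4S,5R)-1,3,4,5-tetrahydroxycyclohexane-1-carboxylic acid | C1[C@H]([C@H]([C@@H](C[C@@]1(C(=O)O)O)O)O)O | starting material
2 | methyl quinate | COC(=O)[C@]1(O)C[C@@H](O)[C@@H](O)[C@H](O)C1 | intermediate
3 | methyl 4,5-O-(1,1,3,3-tetraisopropyldisiloxane-1,3-diyl)quinate (bridge on the trans-4,5-diol; 1-OH and 3-OH free) | COC(=O)[C@]1(O)C[C@@H](O)[C@H]2O[Si](C(C)C)(C(C)C)O[Si](C(C)C)(C(C)C)O[C@@H]2C1 | intermediate
4 | 4,5-O-TIPDS-1-(hydroxymethyl)cyclohexane-1,3,4,5-tetrol (quinic acid numbering and configuration) | OC[C@]1(O)C[C@@H](O)[C@H]2O[Si](C(C)C)(C(C)C)O[Si](C(C)C)(C(C)C)O[C@@H]2C1 | intermediate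
5 | 3-hydroxy-4,5-O-TIPDS-4,5-dihydroxycyclohexan-1-one (quinic acid numbering; 3-OH axial, cis to O4) | O=C1C[C@@H](O)[C@H]2O[Si](C(C)C)(C(C)C)O[Si](C(C)C)(C(C)C)O[C@@H]2C1 | intermediate
6 | 3-O-methanesulfonate of 5 | O=C1C[C@@H](OS(C)(=O)=O)[C@H]2O[Si](C(C)C)(C(C)C)O[Si](C(C)C)(C(C)C)O[C@@H]2C1 | intermediate (not isolated)
7 | (4R,5R)-4,5-O-TIPDS-4,5-dihydroxycyclohex-2-en-1-one | O=C1C=C[C@H]2O[Si](C(C)C)(C(C)C)O[Si](C(C)C)(C(C)C)O[C@@H]2C1 | intermediate
8 | (4R,5R)-2-iodo-4,5-O-TIPDS-4,5-dihydroxycyclohex-2-en-1-one | O=C1C(I)=C[C@H]2O[Si](C(C)C)(C(C)C)O[Si](C(C)C)(C(C)C)O[C@@H]2C1 | intermediate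
9 | (4R,5R)-2-methyl-4,5-O-TIPDS-4,5-dihydroxycyclohex-2-en-1-one (precursor of the key step) | CC1=C[C@H]2O[Si](C(C)C)(C(C)C)O[Si](C(C)C)(C(C)C)O[C@@H]2CC1=O | intermediate
10 | allyl bromide (3-bromoprop-1-ene) | C=CCBr | starting material
11 | lithium (3R,4R,5R)-2,3-dimethyl-4,5-O-TIPDS-4,5-dihydroxycyclohex-1-en-1-olate (3-methyl axial, cis to O4) | [Li+].[O-]C1=C(C)[C@@H](C)[C@H]2O[Si](C(C)C)(C(C)C)O[Si](C(C)C)(C(C)C)O[C@@H]2C1 | intermediate (not isolated)
12 | (2R,3R,4R,5R)-2-allyl-2,3-dimethyl-4,5-O-TIPDS-4,5-dihydroxycyclohexan-1-one (methyls cis; 3-methyl cis to O4; allyl trans to the 3-methyl) | C=CC[C@]1(C)[C@@H](C)[C@H]2O[Si](C(C)C)(C(C)C)O[Si](C(C)C)(C(C)C)O[C@@H]2CC1=O | intermediate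
13 | 10-allyl-10-hydroxy derivative of 12 (C10–OH axial and cis to the C4 methyl; both allyl groups cis) | C=CC[C@]1(C)[C@@H](C)[C@H]2O[Si](C(C)C)(C(C)C)O[Si](C(C)C)(C(C)C)O[C@@H]2C[C@]1(O)CC=C | intermediate
14 | 2,3-O-TIPDS-4,5-dimethyl-bicyclo[4.4.0]dec-7-ene-2,3,10-triol (target numbering; cis-fused; 10-OH cis to 5-CH3) | C[C@H]1[C@H]2O[Si](C(C)C)(C(C)C)O[Si](C(C)C)(C(C)C)O[C@@H]2C[C@]3(O)CC=CC[C@]13C | intermediate
15 | cis-7,8-diol of 14 (C7 and C8 not defined) | C[C@H]1[C@H]2O[Si](C(C)C)(C(C)C)O[Si](C(C)C)(C(C)C)O[C@@H]2C[C@]3(O)CC(O)C(O)C[C@]13C | intermediate
16 | 10-hydroxy-7,8-dione derived from 15 | C[C@H]1[C@H]2O[Si](C(C)C)(C(C)C)O[Si](C(C)C)(C(C)C)O[C@@H]2C[C@]3(O)CC(=O)C(=O)C[C@]13C | intermediate (not isolated)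
17 | (2R,3R,4R,5S)-2,3-O-TIPDS-7-hydroxy-4,5-dimethyl-8-oxo-6,9-diene (TIPDS-bridged dienone diosphenol) | C[C@H]1[C@H]2O[Si](C(C)C)(C(C)C)O[Si](C(C)C)(C(C)C)O[C@@H]2CC3=CC(=O)C(O)=C[C@]13C | intermediate
18 | (4aS,5R,6R,7R)-3,6,7-trihydroxy-4a,5-dimethyl-5,6,7,8-tetrahydronaphthalen-2(4aH)-one (desacyl septeremophilane G) | C[C@H]1[C@@H](O)[C@H](O)CC2=CC(=O)C(O)=C[C@]12C | intermediate
19 | 2,7-bis-O-TBS ether of 18 (target numbering; 3-OH free) | C[C@H]1[C@@H](O)[C@H](O[Si](C)(C)C(C)(C)C)CC2=CC(=O)C(O[Si](C)(C)C(C)(C)C)=C[C@]12C | intermediate
20 | (S)-2-methylbutan-1-ol | CC[C@H](C)CO | starting material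
21 | (S)-2-methylbutanal | CC[C@H](C)C=O | intermediate
22 | triethyl 4-phosphonocrotonate, ethyl (E)-4-(diethoxyphosphoryl)but-2-enoate | CCOC(=O)/C=C/CP(=O)(OCC)OCC | starting material
23 | ethyl (2E,4E,6S)-6-methylocta-2,4-dienoate | CC[C@H](C)/C=C/C=C/C(=O)OCC | intermediate
24 | (2E,4E,6S)-6-methylocta-2,4-dienoic acid | CC[C@H](C)/C=C/C=C/C(=O)O | intermediate
25 | (2E,4E,6S)-6-methylocta-2,4-dienoic 2,4,6-trichlorobenzoic anhydride | CC[C@H](C)/C=C/C=C/C(=O)OC(=O)c1c(Cl)cc(Cl)cc1Cl | intermediate (not isolated)
26 | 2,7-bis-O-TBS septeremophilane G | C[C@H]1[C@@H](OC(=O)/C=C/C=C/[C@@H](C)CC)[C@H](O[Si](C)(C)C(C)(C)C)CC2=CC(=O)C(O[Si](C)(C)C(C)(C)C)=C[C@]12C | intermediate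
27 | septeremophilane G, (4aS,5R,6R,7R)-3,7-dihydroxy-4a,5-dimethyl-2-oxo-2,4a,5,6,7,8-hexahydronaphthalen-6-yl (2E,4E,6S)-6-methylocta-2,4-dienoate | CC[C@H](C)/C=C/C=C/C(=O)O[C@H]1[C@H](O)CC2=CC(=O)C(O)=C[C@]2(C)[C@H]1C | target

## Step count and least certain steps

Total step count: 19 steps. Longest linear sequence: 16 steps (steps 1–14, 18 and 19, from 1); the side chain takes 3 steps (15–17).

**Step 8 (key step).**
- Most likely to go wrong: slow C-alkylation of the hindered, fully substituted enolate 11 in the cuprate medium. Proton exchange with product 12 would then set in (allylation at C1, E1cB loss of the C2 siloxy group), or O-allylation would compete. A smaller risk is erosion of facial selectivity at C4 if the half-chair is less biased than argued.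
- Fallback: setting out from 9, the cuprate addition is run as before, but 11 is trapped on oxygen with allyl chloroformate to give the isolable allyl enol carbonate F1. Pd(PPh3)4 (catalytic, THF, rt) then ionises the carbonate, CO2 is lost and the enolate/π-allylpalladium pair recombines at C5 (Tsuji decarboxylative allylation), coming back to the route at 12. An SN2 alkylation of an aggregated lithium enolate is thus replaced by a zerovalent-palladium-catalysed allylation under neutral conditions, a known way to α-quaternary ketones from tetrasubstituted enol carbonates; the facial argument at C5 is unchanged.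

**Step 12.**
- Most likely to go wrong: incomplete elimination of the tertiary C10 hydroxyl, methylthiomethyl ether formation on the tertiary alcohol or on the enol by activated DMSO, or oxidative cleavage of C7–C8.
- Fallback: setting out from 15, oxidation with 2-iodoxybenzoic acid (DMSO, rt), which converts cyclic 1,2-diols to 1,2-diones without cleavage and cannot activate a tertiary alcohol, gives the isolable hydroxy diosphenol F2. Acid-catalysed dehydration of the β-hydroxy ketone (TsOH, toluene, 60 °C) then comes back to the route at 17. Oxidation and elimination are separated and can each be optimised.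

**Step 14.**
- Most likely to go wrong: insufficient discrimination between the C2 and C3 hydroxyls (bis-silylation or a C3 silyl ether), or silyl migration between them.
- Fallback: setting out from 18, one equivalent of TBSCl with Et3N caps only the acidic enol and gives the 7-O-TBS diol F3. Heating F3 with Bu2SnO (toluene, azeotropic removal of water) gives the 2,3-O-dibutylstannylene acetal F4, in which the less hindered O2 is the activated oxygen; TBSCl then silylates O2 and comes back to the route at 19. Site selection by tin-acetal activation of the nucleophile replaces steric discrimination of a free diol.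

**Step 18.**
- Most likely to go wrong: sluggish acylation of the hindered C3 hydroxyl, DMAP-induced isomerisation of or conjugate addition to the dienoyl unit, or base-induced migration of the C2 silyl group to O3.
- Fallback: setting out from 19, the small diethylphosphonoacetic acid is attached first (DCC, catalytic DMAP) to give the phosphonoacetate F5. Aldehyde 21 is homologated with Ph3P=CHCHO to (2E,4S)-4-methylhex-2-enal F6. Horner–Wadsworth–Emmons olefination of F6 with F5 (LiCl, DBU, MeCN) forms the C2′=C3′ bond E-selectively and comes back to the route at 26. The dienoate is assembled on the molecule and is not delivered as a bulky acylating agent.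

## Further compounds

F1 | step 8 | allyl (3R,4R,5R)-2,3-dimethyl-4,5-O-TIPDS-4,5-dihydroxycyclohex-1-en-1-yl carbonate | C=CCOC(=O)OC1=C(C)[C@@H](C)[C@H]2O[Si](C(C)C)(C(C)C)O[Si](C(C)C)(C(C)C)O[C@@H]2C1
F2 | step 12 | 10-hydroxy diosphenol (7-hydroxy-8-oxo-6-ene with tertiary 10-OH; TIPDS on O2/O3) | C[C@H]1[C@H]2O[Si](C(C)C)(C(C)C)O[Si](C(C)C)(C(C)C)O[C@@H]2C[C@]3(O)CC(=O)C(O)=C[C@]13C
F3 | step 14 | 7-O-TBS ether of 18 (2-OH and 3-OH free) | C[C@H]1[C@@H](O)[C@H](O)CC2=CC(=O)C(O[Si](C)(C)C(C)(C)C)=C[C@]12C
F4 | step 14 | 2,3-O-dibutylstannylene acetal of F3 | C[C@H]1[C@H]2O[Sn](CCCC)(CCCC)O[C@@H]2CC3=CC(=O)C(O[Si](C)(C)C(C)(C)C)=C[C@]13C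
F5 | step 18 | 3-O-(diethylphosphonoacetyl) derivative of 19 | C[C@H]1[C@@H](OC(=O)CP(=O)(OCC)OCC)[C@H](O[Si](C)(C)C(C)(C)C)CC2=CC(=O)C(O[Si](C)(C)C(C)(C)C)=C[C@]12C
F6 | step 18 | (2E,4S)-4-methylhex-2-enal | CC[C@H](C)/C=C/C=O
A1 | alternative 1 | trans-1,2-divinylcyclohexanol precursor (C4 methyl, C3 dioxolane, methyl and vinyl on C5, hydroxyl and vinyl on C10; trans-divinyl arrangement assumed) | C[C@H]1C2(OCCO2)CC[C@@](O)(C=C)[C@]1(C)C=C
A2 | alternative 1 | (E)-cyclodec-5-enone from the oxy-Cope shift (C10 ketone, C5=C6 olefin, C3 dioxolane) | C/C1=C\CCCC(=O)CCC2(OCCO2)[C@@H]1C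
A3 | alternative 1 | decalinol (C10–OH, C6=C7, C3 dioxolane, 4,5-dimethyl) | C[C@H]1C2(OCCO2)CC[C@@]3(O)CCC=C[C@]13C
A4 | alternative 2 | acyclic triene: 7-MOM-oxy-8-TBS-oxy diene tethered to the (E)-vinyl sulfone, 2-OTBS, 3-OPMB, 4-methyl (C7=C8 geometry not fixed) | COCOC=C(O[Si](C)(C)C(C)(C)C)/C=C/C[C@@H](O[Si](C)(C)C(C)(C)C)[C@H](OCc1ccc(OC)cc1)[C@H](C)/C(C)=C/S(=O)(=O)c1ccccc1
A5 | alternative 2 | bicyclic sulfone (trans-fused; C8 silyl enol ether, C7 MOM ether, C6 phenylsulfonyl) | C[C@H]1[C@@H](OCc2ccc(OC)cc2)[C@H](O[Si](C)(C)C(C)(C)C)C[C@H]2C=C(O[Si](C)(C)C(C)(C)C)C(OCOC)C(S(=O)(=O)c3ccccc3)[C@]12C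
A6 | alternative 3 | 4-methyl-4-[(2R,3R)-3-(4-methoxybenzyloxy)-4-oxopentan-2-yl]cyclohexa-2,5-dien-1-one | O=C1C=CC(C)(C=C1)[C@@H](C)[C@@H](OCc1ccc(OC)cc1)C(C)=O
A7 | alternative 3 | cis-fused bicyclic diketone (C2 and C8 ketones, C6=C7, 3-OPMB, 4,5-dimethyl) | C[C@H]1[C@@H](OCc3ccc(OC)cc3)C(=O)C[C@@H]2CC(=O)C=C[C@]12C
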